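Remarks on the chemistry (assumptions, stated once):
- Sense of induction in step 7: quinidine is assumed to behave as it does with simple cis-fused bicyclic succinic anhydrides, so that methanol enters at the carbonyl on the ring carbon that becomes C1 (R). If the crowded substrate responds in the opposite sense, quinine is used in the same procedure.
- Compounds 4 and 10 are treated as purchasable.
- Check of structures: the target has CO2Me, CO2H and both ring methyls on one face and both pyranones on the other. This is what addition to the convex face of 3 delivers, so no structure needed correction.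
- One design change: aqueous cleavage of the azine unavoidably opens the anhydride, and free hydrazine would acylate it. Step 3 is therefore run at low pH and ends with re-closure of the anhydride.

## Structural features

The target is a fully substituted cyclobutane, numbered here C1 (CO2Me, H), C2 (CO2H, H), C3 (neighbour of C2) and C4 (neighbour of C1). C3 and C4 are quaternary; each carries a methyl group and a 4-methoxy-3-methyl-2-oxo-2H-pyran-6-yl ring bonded through C6' (pyranone atoms primed). All four ring carbons are contiguous stereocentres, C1 (R), C2 (S), C3 (R), C4 (S): ester, acid and both methyls lie on one face, both pyranones on the other. Apart from the ester/acid difference the molecule has a mirror plane through the midpoints of C1–C2 and C3–C4. It is therefore a desymmetrised meso compound, and its absolute configuration can be set by one late differentiation of two enantiotopic carbonyl groups. Fragile points are the C1–H and C2–H bonds (α to carbonyls, epimerisable by base to the trans series), the 2-pyranones (vinylogous lactones opened by hydroxide and strong nucleophiles), and the half-ester, which cannot be made by unselective esterification or saponification. The real difficulty is the C3–C4 pair: two adjacent quaternary carbons holding two large heteroaryl groups cis to each other and trans to the C1/C2 carboxyl carbons. The key step exploits this pair: the two C6' carbons are cis substituents on C3 and C4, so they can arrive together as C3 and C6 of a 1,2,4,5-tetrazine adding to a C3=C4 double bond of a cyclobutene whose C1/C2 carboxyls are tied back as a cis-fused anhydride. That anhydride locks C1/C2 cis, shields one alkene face, and is the meso electrophile of the last step.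

## Logic of the disconnections

13 ⇒ 12. The MeO–C(=O) bond at C1 is cut and the C1 and C2 carbonyl carbons are joined through one oxygen. The reason is the hidden mirror plane: 12 is meso, so no absolute configuration has to be carried through the synthesis. The demand is a chiral mediator that opens only the carbonyl on the (R) ring carbon, under conditions too mild to epimerise C1–H or C2–H.

12 ⇒ 11. The two O–CH3 bonds at C4' are cut. A 4-hydroxy-2-pyranone is the direct product of a malonyl annulation, so the methyls are best added afterwards. The demand is methylation at O4' and not at the C2' carbonyl oxygen, in a medium that leaves the anhydride closed.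

11 ⇒ 9 + 10. In each pyranone the C4'–C5' and O1'–C2' bonds are cut. Each heterocycle then separates into an enol unit (O1', C6', C5') that belongs to the core and a three-carbon unit (C2', C3' with its methyl, C4') that is 10. The gain is large: both rings shrink to two-carbon side chains. The demand is that each enol reacts with its own molecule of 10 and is not bridged to its cis neighbour.

9 ⇒ 8. The two O–Si bonds are cut, leaving two methyl ketones. Because C3 and C4 are quaternary, enolisation can only go towards the methyl groups; the demand is merely a method that spares the anhydride.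

8 ⇒ 6. The two ketone C=O groups are reconnected through N–N as a cyclic azine (retro-hydrolysis). The reason is that a cis-1,4-diketone on adjacent quaternary carbons is the hydrolysis product of a 4,5-dihydropyridazine. Two side chains become one ring and the compound becomes a cycloadduct. The forward step must remove hydrazine irreversibly and must re-close the anhydride, which passes through 7.

6 ⇒ 3 + 4 (through 5). The bonds from C3 and C4 to the two azine carbons are cut. This removes both quaternary centres, two C–C bonds and the C3/C4 relative configuration in one operation, leaving a flat symmetric alkene and a symmetric diene. The demand is severe: a tetrasubstituted dienophile must react, and it must do so on the face away from the anhydride.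

3 ⇒ 1 + 2. The two σ bonds of the cyclobutene that join the alkyne carbons to the anhydride carbons are cut (retro-[2+2]). Both fragments are commodity chemicals. The forward step needs triplet sensitisation and an excess of 2 so that excited 1 does not add a second time to 3.

## Other disconnections considered

Alternative 1: The cut is the C1–C4 σ bond of cyclobutene A2, which traces the four-membered ring back to a three-membered ring with one exocyclic carbon.
- Forward key step: photolysis or thermolysis of tosylhydrazone sodium salt A1 should give, through the diazo compound, a cyclopropylcarbene. One of its two equivalent quaternary ring carbons shifts to the carbene centre and expands the ring to A2.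
- In favour: the cis relation of the quaternary carbons already exists in the cyclopropane and is retained by a migrating carbon. Either ring bond can migrate with the same result. Ring expansion of cyclopropylcarbenes is a known reaction class, so on precedent for the key step this alternative is better founded than the chosen cycloaddition.
- Against: the carbene can also fragment to an alkene and an alkyne or insert into C–H bonds. The 2-pyranones absorb where the diazo group does and are photolabile. A1 must be built with two finished pyranones on a tetrasubstituted cyclopropane, which moves the quaternary-carbon problem without solving it. A2 contains neither carboxyl carbon, so two one-carbon units must still be added cis to each other and anti to the pyranones (for instance PdCl2/CuCl2-mediated bis-methoxycarbonylation with CO and MeOH to the meso diester A5), and the diester then desymmetrised.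
- Comparison: on structure the chosen plan is ahead, because after its key step every carbon attached to the ring is in place and the C1/C2 carboxyls already sit in the anhydride. On stereocontrol the two are equal: in both a reagent approaches the face away from the large groups and the methyls end up syn to the carboxyls. On step count the alternative should be longer than seven steps.

Alternative 2: The cut is the C5'–C6' and O1'–C2' bonds of both pyranones, leaving a cyclobutane with four carboxyl-level substituents.
- Forward key step: two equivalents of the lithium dienolate of ester A4 would be acylated at their γ-carbons by bis(acid chloride) A3, and the δ-keto esters lactonised to the meso diester A5.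
- In favour: each pyranone arrives with its 4-methoxy and 3-methyl groups, so the O4'/O2' methylation question does not arise; here the alternative is better. A5 is one enantiotopic ester hydrolysis from 13. The quaternary carbons could come from a photochemical [2+2] reaction, a class that tolerates full substitution and is better precedented than the chosen thermal cycloaddition.
- Against: both acyl carbons of A3 are neopentyl-like, cis and adjacent, so A3 should exist largely in a cyclic anhydride or pseudo-chloride form. After the first acylation the new acidic methylene can attack the neighbouring acyl chloride and close a five-membered 1,3-diketone ring instead of accepting a second dienolate. α- versus γ-acylation is sensitive to hindrance. The four carboxyl carbons of the core must first be differentiated pairwise.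
- Comparison: on structure the plans are equal, since both use the same hidden symmetry. On mechanism the chosen plan makes the pyranone-forming bonds one atom further from the quaternary carbons, which should be less hindered, but it carries the untested cycloaddition. On step economy they are about equal once the carboxyl differentiation is counted.

Alternative 3: The cut is the C3–C4 bond between the quaternary carbons, which is the C7–C8 bond of cyclooctatriene A7.
- Forward key step: tetraene A6 has one pyranone on the outside and one on the inside of its termini. It should close thermally in the conrotatory 8π mode to A7 with the two methyls cis. A7 should equilibrate by disrotatory 6π closure with bicyclo[4.2.0]octadiene A8, whose cyclohexadiene would be cleaved oxidatively to the C1/C2 carboxyls.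
- In favour: the hardest bond is made in a thermally allowed, stereospecific pericyclic step with the configuration written in alkene geometry. The cascade builds the whole cyclobutane without reagents. In atom economy and elegance of the key step this alternative is the better one.
- Against: A6 needs four double bonds of defined geometry, including a (Z,Z)-diene and a trisubstituted alkene with a pyranone inside. This raises the barrier of the helical transition state and invites Z/E isomerisation. The 6π step poses a torquoselectivity and equilibrium question (new ring syn to methyls or to pyranones). Cleavage of the diene of A8 must spare the electron-rich C5'=C6' bonds of two pyranones.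
- Comparison: on structure both use the cis relation at C3/C4, the alternative by forming C3–C4 itself, the chosen plan by adding both substituent carbons to a preformed C3=C4 bond. On mechanism both key steps are pericyclic and unproven at this substitution level, so they are equal in risk; the chosen plan needs only facial selectivity, the alternative also alkene geometry, torquoselectivity and chemoselective oxidation. On step economy the chosen plan should be shorter, since A6 alone needs a long stereocontrolled polyene assembly and the end game (as 12 to 13) is the same.

Key step: step 2

## Route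

Step 1
Reactants: 1 maleic anhydride; 2 but-2-yne
Product: 3 6,7-dimethyl-3-oxabicyclo[3.2.0]hept-6-ene-2,4-dione (cis-fused; meso)
Conditions: hν (350 nm, Pyrex), Ph2CO (0.1 equiv), 2 (5 equiv), EtOAc, −10 °C
Reagents that add atoms: none
Why: Triplet-sensitised [2+2] photocycloaddition of an enone-type chromophore to an alkyne; the five-membered anhydride can only be cis-fused to the new cyclobutene, so both new stereocentres are set by ring constraint. Excess 2 keeps excited 1 from adding a second time to the product alkene.

Step 2
Reactants: 3 6,7-dimethyl-3-oxabicyclo[3.2.0]hept-6-ene-2,4-dione; 4 3,6-dimethyl-1,2,4,5-tetrazine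
Product: 6 2,3,6,7-tetramethyl-10-oxa-4,5-diazatricyclo[6.3.0.0(2,7)]undeca-3,5-diene-9,11-dione (meso; C2/C7 methyls syn to the anhydride ring), via tetraazabicyclo[2.2.2]octadiene cycloadduct 5 (not isolated)
Conditions: 4 (2 equiv), CH2Cl2, 12 kbar, 40 °C; then 1 bar, 40 °C (−N2)
Reagents that add atoms: none
Why: Proposed new method: the electron-poor diazadiene of 4 (termini C3 and C6) and the strained, alkyl-substituted alkene of 3 should combine in a concerted, suprafacial inverse-electron-demand [4+2] cycloaddition to give 5, which expels N2 by retro-[4+2] and leaves the cyclic azine 6; the closest known reaction type is the tetrazine (Carboni–Lindsey) cycloaddition to less substituted cyclobutenes and other strained alkenes, which has not been shown on a tetrasubstituted cyclobutene forming two adjacent quaternary carbons. The only ring closed, the six-membered dihydropyridazine, is closed by cycloaddition (both C–C bonds in one suprafacial event) and revealed by cycloreversion, not by a separate cyclisation. The new stereocentres are the two ring-fusion carbons: their cis relation follows from suprafacial addition to a ring alkene, and their relation to C1/C5 of 3 from attack on the convex face, anti to the folded anhydride ring, which pushes both methyls to the anhydride side. Facial selectivity is the only selectivity required, because alkene and tetrazine are both symmetric, and the cis-fused bicyclo[3.2.0] shape provides it. High pressure is chosen because the bond-forming step has a strongly negative activation volume, which should offset the steric penalty of four methyl groups; release of cyclobutene strain and irreversible loss of N2 drive the reaction. The quaternary ring-fusion carbons prevent tautomerisation of 6 to a 1,4-dihydropyridazine and aromatisation, and the cis-fused anhydride prevents conrotatory thermal opening of 3.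

Step 3
Reactants: 6 2,3,6,7-tetramethyl-10-oxa-4,5-diazatricyclo[6.3.0.0(2,7)]undeca-3,5-diene-9,11-dione
Product: 8 6,7-diacetyl-6,7-dimethyl-3-oxabicyclo[3.2.0]heptane-2,4-dione (meso; methyls syn to the anhydride ring), via diketo diacid 7 (not isolated)
Conditions: i. 2 M H2SO4, THF, 60 °C, EtOAc extraction; ii. Ac2O, 80 °C
Reagents that add atoms: water, O
Why: Acid hydrolysis of both C=N bonds of a cyclic azine (reverse of the condensation of a 1,4-diketone with hydrazine); at low pH hydrazine stays in the aqueous phase as its non-nucleophilic hydrazinium salt, so it can neither re-condense nor acylate, and the anhydride opened to 7 is re-closed by dehydration, which only the cis-diacid can undergo. C3/C4 are quaternary and each acetyl is trans to its neighbouring carboxyl, so no stereocentre is at risk and no lactol can form.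

Step 4
Reactants: 8 6,7-diacetyl-6,7-dimethyl-3-oxabicyclo[3.2.0]heptane-2,4-dione
Product: 9 6,7-dimethyl-6,7-bis[1-(trimethylsilyloxy)ethenyl]-3-oxabicyclo[3.2.0]heptane-2,4-dione (meso; methyls syn to the anhydride ring)
Conditions: TMSOTf (2.4 equiv), Et3N (3 equiv), CH2Cl2, 0 °C
Reagents that add atoms: trimethylsilyl trifluoromethanesulfonate, C[Si](C)(C)OS(=O)(=O)C(F)(F)F
Why: Soft enolisation of two methyl ketones with a silyl triflate and a tertiary amine; each ketone has α-hydrogens only on its methyl group, so the terminal enol silane is the only regioisomer, and the less reactive anhydride α-positions should be left alone at 0 °C with a small excess of reagent.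

Step 5
Reactants: 9 6,7-dimethyl-6,7-bis[1-(trimethylsilyloxy)ethenyl]-3-oxabicyclo[3.2.0]heptane-2,4-dione; 10 2-methylpropanedioyl dichloride
Product: 11 6,7-bis(4-hydroxy-3-methyl-2-oxo-2H-pyran-6-yl)-6,7-dimethyl-3-oxabicyclo[3.2.0]heptane-2,4-dione (meso; methyls syn to the anhydride ring)
Conditions: 10 (3 equiv), Et2O, −78 °C to 20 °C (9 added to 10)
Reagents that add atoms: none
Why: Twofold pyranone annulation of a ketone enol silane with a malonyl dichloride: C-acylation at the enol carbon (future C5') by one acyl chloride, then O-acylation of the enolised diketone by the second (probably through the acylketene) closes each 4-hydroxy-3-methyl-2-pyranone as a six-membered lactone. Inverse addition into excess 10 favours one molecule of 10 per enol silane; no stereocentre is touched and the anhydride is inert to acid chloride and HCl.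

Step 6
Reactants: 11 6,7-bis(4-hydroxy-3-methyl-2-oxo-2H-pyran-6-yl)-6,7-dimethyl-3-oxabicyclo[3.2.0]heptane-2,4-dione
Product: 12 6,7-bis(4-methoxy-3-methyl-2-oxo-2H-pyran-6-yl)-6,7-dimethyl-3-oxabicyclo[3.2.0]heptane-2,4-dione (meso; methyls syn to the anhydride ring)
Conditions: Me2SO4 (2.5 equiv), K2CO3 (2.5 equiv), dry acetone, 40 °C
Reagents that add atoms: dimethyl sulfate, COS(=O)(=O)OC
Why: O-Alkylation of a vinylogous acid (4-hydroxy-2-pyranone, pKa about 5) with a sulfate ester and a mild heterogeneous base, conditions under which this ring system is expected to give the 4-methoxy-2-pyranone and not the 2-methoxy-4-pyranone. Dry acetone and insoluble carbonate are chosen so that the anhydride stays closed.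

Step 7
Reactants: 12 6,7-bis(4-methoxy-3-methyl-2-oxo-2H-pyran-6-yl)-6,7-dimethyl-3-oxabicyclo[3.2.0]heptane-2,4-dione
Product: 13 (1S,2R,3S,4R)-4-(methoxycarbonyl)-2,3-bis(4-methoxy-3-methyl-2-oxo-2H-pyran-6-yl)-2,3-dimethylcyclobutane-1-carboxylic acid (target; in the route numbering C1 R; C2 S; C3 R; C4 S)
Conditions: quinidine (1.1 equiv), MeOH (3 equiv), PhMe, −55 °C; 1 M HCl work-up
Reagents that add atoms: methanol, CO
Why: Cinchona-alkaloid-mediated desymmetrising alcoholysis of a meso cyclic anhydride: the quinuclidine nitrogen activates methanol by general-base catalysis within the chiral pocket and differentiates the two enantiotopic carbonyls, so opening at the carbonyl on the (R) ring carbon fixes C1 (R), C2 (S), C3 (R) and C4 (S) together. Low temperature and the absence of strong base leave C1–H, C2–H and the pyranones untouched; quinidine is recovered from the acid wash.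

## Compound list

1 | maleic anhydride | O=C1OC(=O)C=C1 | starting material
2 | but-2-yne | CC#CC | starting material
3 | 6,7-dimethyl-3-oxabicyclo[3.2.0]hept-6-ene-2,4-dione (cis-fused, meso) | O=C1OC(=O)[C@@H]2[C@H]1C(C)=C2C | intermediate
4 | 3,6-dimethyl-1,2,4,5-tetrazine | Cc1nnc(C)nn1 | starting material
5 | first [4+2] adduct of 3 and 4: 1,4-dimethyl-2,3,5,6-tetraazabicyclo[2.2.2]octa-2,5-diene fused through C7–C8 (each bearing methyl) to the cyclobutane anhydride, methyls syn to the anhydride | O=C1OC(=O)[C@@H]2[C@H]1[C@@]3(C)C4(C)N=NC(C)(N=N4)[C@@]23C | intermediate (not isolated)
6 | 2,3,6,7-tetramethyl-10-oxa-4,5-diazatricyclo[6.3.0.0(2,7)]undeca-3,5-diene-9,11-dione (meso, C2/C7 methyls syn to the anhydride) | O=C1OC(=O)[C@@H]2[C@H]1[C@@]3(C)C(C)=NN=C(C)[C@@]23C | intermediate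
7 | 3,4-diacetyl-3,4-dimethylcyclobutane-1,2-dicarboxylic acid (meso; carboxyls and methyls on one face, acetyls on the other) | OC(=O)[C@@H]1[C@H](C(=O)O)[C@@](C)(C(C)=O)[C@@]1(C)C(C)=O | intermediate (not isolated)
8 | 6,7-diacetyl-6,7-dimethyl-3-oxabicyclo[3.2.0]heptane-2,4-dione (meso, methyls syn to the anhydride) | O=C1OC(=O)[C@@H]2[C@H]1[C@@](C)(C(C)=O)[C@@]2(C)C(C)=O | intermediate
9 | 6,7-dimethyl-6,7-bis[1-(trimethylsilyloxy)ethenyl]-3-oxabicyclo[3.2.0]heptane-2,4-dione (meso, methyls syn to the anhydride) | O=C1OC(=O)[C@@H]2[C@H]1[C@@](C)(C(=C)O[Si](C)(C)C)[C@@]2(C)C(=C)O[Si](C)(C)C | intermediate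
10 | 2-methylpropanedioyl dichloride | CC(C(Cl)=O)C(Cl)=O | starting material
11 | 6,7-bis(4-hydroxy-3-methyl-2-oxo-2H-pyran-6-yl)-6,7-dimethyl-3-oxabicyclo[3.2.0]heptane-2,4-dione (meso, methyls syn to the anhydride) | O=C1OC(=O)[C@@H]2[C@H]1[C@@](C)(c3cc(O)c(C)c(=O)o3)[C@@]2(C)c1cc(O)c(C)c(=O)o1 | intermediate
12 | 6,7-bis(4-methoxy-3-methyl-2-oxo-2H-pyran-6-yl)-6,7-dimethyl-3-oxabicyclo[3.2.0]heptane-2,4-dione (meso, methyls syn to the anhydride) | O=C1OC(=O)[C@@H]2[C@H]1[C@@](C)(c3cc(OC)c(C)c(=O)o3)[C@@]2(C)c1cc(OC)c(C)c(=O)o1 | intermediate
13 | (1S,2R,3S,4R)-4-(methoxycarbonyl)-2,3-bis(4-methoxy-3-methyl-2-oxo-2H-pyran-6-yl)-2,3-dimethylcyclobutane-1-carboxylic acid (CNP0481603.1) | COC(=O)[C@@H]1[C@H](C(=O)O)[C@@](C)(c2cc(OC)c(C)c(=O)o2)[C@@]1(C)c1cc(OC)c(C)c(=O)o1 | target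

## Step count and least certain steps

Total: 7 steps. Longest linear sequence: 7 steps (1 to 13).

Step 2 (key step, proposed new method). The most likely failure is that the cycloaddition does not proceed at a useful rate. A dialkyl tetrazine is the least electrophilic of its class, and it must bond to both carbons of a tetrasubstituted alkene whose methyls are forced towards the anhydride. Slow conversion would let 4 decay. The fallback uses known chemistry, sets out from 1 and returns at 7:
- 3,4-dimethylhexane-2,5-dione F1 (purchased) is cyclodehydrated (TsOH, PhMe, reflux; Paal–Knorr) to 2,3,4,5-tetramethylfuran F2.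
- F2 is oxidised with Br2 in MeOH/Na2CO3 at −40 °C to 2,5-dimethoxy-2,3,4,5-tetramethyl-2,5-dihydrofuran F3, a cis-locked masked ene-dione whose ketal isomers are equivalent for this purpose.
- Sensitised [2+2] photocycloaddition of 1 to the tetrasubstituted alkene of F3 (Ph2CO, MeCN, 350 nm) should give the cis-anti-cis tricycle 8,10-dimethoxy-1,7,8,10-tetramethyl-4,9-dioxatricyclo[5.3.0.0(2,6)]decane-3,5-dione F4. Its two ketal carbons are already cis on C3/C4 and anti to the anhydride.
- Aqueous H2SO4/THF unmasks both ketones and opens the anhydride to give 7, which rejoins the route at the second operation of step 3.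

Step 3. Hydrolysis may stall, because the ring-opened keto-hydrazone re-closes to the azine quickly. The freed 1,4-diketone may also undergo acid-catalysed intramolecular aldol condensation on prolonged heating. The fallback changes hydrolysis to oxidative cleavage: ozonolysis of both C=N bonds of 6 (O3, CH2Cl2, −78 °C, then Me2S), a cleavage known for azines and hydrazones. It sets out from 6 and returns at 8 with the anhydride intact and no free hydrazine, and it makes no new compound.

Step 5. One molecule of 10 may bridge the two cis enol silanes, and the HCl released may protodesilylate unreacted enol silane back to the ketone. The fallback is a stepwise acylation–lactonisation that sets out from 8 and returns at 11: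
- Both methyl ketones are C-acylated under magnesium-mediated soft enolisation (MgBr2·OEt2, i-Pr2NEt, CH2Cl2) with methyl 3-chloro-2-methyl-3-oxopropanoate F5, made from 10 and one equivalent of MeOH.
- This should give the bis(3,5-dioxo ester) 6,7-bis(5-methoxy-4-methyl-3,5-dioxopentanoyl)-6,7-dimethyl-3-oxabicyclo[3.2.0]heptane-2,4-dione F6.
- F6 is lactonised with loss of methanol (DBU, PhMe, 60 °C) to 11.

Step 6. The anhydride may be opened by pyranolate or carbonate, after which the carboxylate is methylated, and some methylation may occur at the C2' carbonyl oxygen. The fallback gives up the anhydride deliberately; it sets out from 11 and returns at 13: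
- 11 is opened with MeOH/DMAP to the racemic half-ester F7.
- All three acidic OH groups are methylated (Me2SO4, K2CO3, acetone, reflux) to the meso dimethyl ester F8, the same compound as A5.
- F8 is desymmetrised by enzymatic hydrolysis of one enantiotopic ester (pig liver esterase or a lipase chosen for the required sense, pH 7 phosphate buffer, acetone cosolvent) to 13.

Step 7. Discrimination between the enantiotopic carbonyls may be poor, or in the wrong sense, and opening may be slow, because both carbonyls are shielded by the syn methyls, a situation outside the usual substrate range. The fallback is resolution; it sets out from 12 and returns at 13: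
- Non-selective methanolysis (MeOH, Et3N cat., CH2Cl2) gives the racemic half-ester F9.
- F9 is resolved by crystallising the 1-phenylethylammonium salt F10 (one enantiomer of the amine, whichever gives the less soluble salt with 13).
- Acidification releases 13.

## Further compounds

F1 | step 2 | 3,4-dimethylhexane-2,5-dione (purchased, mixture of stereoisomers) | CC(=O)C(C)C(C)C(C)=O
F2 | step 2 | 2,3,4,5-tetramethylfuran | Cc1oc(C)c(C)c1C
F3 | step 2 | 2,5-dimethoxy-2,3,4,5-tetramethyl-2,5-dihydrofuran (ketal isomers) | COC1(C)OC(C)(OC)C(C)=C1C
F4 | step 2 | 8,10-dimethoxy-1,7,8,10-tetramethyl-4,9-dioxatricyclo[5.3.0.0(2,6)]decane-3,5-dione (cis-anti-cis, C1/C7 methyls syn to the anhydride) | O=C1OC(=O)[C@@H]2[C@H]1[C@@]3(C)C(C)(OC)OC(C)(OC)[C@@]23C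
F0 | step 3 | none | none
F5 | step 5 | methyl 3-chloro-2-methyl-3-oxopropanoate (racemic) | COC(=O)C(C)C(Cl)=O
F6 | step 5 | 6,7-bis(5-methoxy-4-methyl-3,5-dioxopentanoyl)-6,7-dimethyl-3-oxabicyclo[3.2.0]heptane-2,4-dione (methyls syn to the anhydride) | O=C1OC(=O)[C@@H]2[C@H]1[C@@](C)(C(=O)CC(=O)C(C)C(=O)OC)[C@@]2(C)C(=O)CC(=O)C(C)C(=O)OC
F7 | step 6 | racemic 4-(methoxycarbonyl)-2,3-bis(4-hydroxy-3-methyl-2-oxo-2H-pyran-6-yl)-2,3-dimethylcyclobutane-1-carboxylic acid (both enantiomers, relative configuration as in 13) | COC(=O)[C@@H]1[C@H](C(=O)O)[C@@](C)(c2cc(O)c(C)c(=O)o2)[C@@]1(C)c1cc(O)c(C)c(=O)o1.COC(=O)[C@H]1[C@@H](C(=O)O)[C@](C)(c2cc(O)c(C)c(=O)o2)[C@]1(C)c1cc(O)c(C)c(=O)o1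
F8 | step 6 | dimethyl 3,4-bis(4-methoxy-3-methyl-2-oxo-2H-pyran-6-yl)-3,4-dimethylcyclobutane-1,2-dicarboxylate (meso, esters and methyls on one face) | COC(=O)[C@@H]1[C@H](C(=O)OC)[C@@](C)(c2cc(OC)c(C)c(=O)o2)[C@@]1(C)c3cc(OC)c(C)c(=O)o3
F9 | step 7 | racemic 13 (both enantiomers) | COC(=O)[C@@H]1[C@H](C(=O)O)[C@@](C)(c2cc(OC)c(C)c(=O)o2)[C@@]1(C)c1cc(OC)c(C)c(=O)o1.COC(=O)[C@H]1[C@@H](C(=O)O)[C@](C)(c2cc(OC)c(C)c(=O)o2)[C@]1(C)c1cc(OC)c(C)c(=O)o1
F10 | step 7 | 1-phenylethylammonium salt of 13 (single amine enantiomer, drawn without its configuration) | COC(=O)[C@@H]1[C@H](C(=O)[O-])[C@@](C)(c2cc(OC)c(C)c(=O)o2)[C@@]1(C)c1cc(OC)c(C)c(=O)o1.CC([NH3+])c1ccccc1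
A1 | alternative 1 | sodium salt of the tosylhydrazone of cis-2,3-bis(4-methoxy-3-methyl-2-oxo-2H-pyran-6-yl)-2,3-dimethylcyclopropane-1-carbaldehyde | [Na+].Cc1ccc(cc1)S(=O)(=O)[N-]N=CC1[C@@](C)(c2cc(OC)c(C)c(=O)o2)[C@@]1(C)c1cc(OC)c(C)c(=O)o1
A2 | alternative 1 | cis-3,4-dimethyl-3,4-bis(4-methoxy-3-methyl-2-oxo-2H-pyran-6-yl)cyclobut-1-ene (meso) | C1=C[C@@](C)(c2cc(OC)c(C)c(=O)o2)[C@@]1(C)c3cc(OC)c(C)c(=O)o3
A3 | alternative 2 | dimethyl 3,4-bis(chlorocarbonyl)-3,4-dimethylcyclobutane-1,2-dicarboxylate (meso, esters and methyls on one face) | COC(=O)[C@@H]1[C@H](C(=O)OC)[C@@](C)(C(Cl)=O)[C@@]1(C)C(Cl)=O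
A4 | alternative 2 | methyl (E)-3-methoxy-2-methylbut-2-enoate | CO/C(C)=C(\C)C(=O)OC
A5 | alternative 2 | dimethyl 3,4-bis(4-methoxy-3-methyl-2-oxo-2H-pyran-6-yl)-3,4-dimethylcyclobutane-1,2-dicarboxylate (meso) | COC(=O)[C@@H]1[C@H](C(=O)OC)[C@@](C)(c2cc(OC)c(C)c(=O)o2)[C@@]1(C)c3cc(OC)c(C)c(=O)o3
A6 | alternative 3 | 6,6'-[(2E,4Z,6Z,8Z)-deca-2,4,6,8-tetraene-2,9-diyl]bis(4-methoxy-3-methyl-2H-pyran-2-one) | C/C(c1cc(OC)c(C)c(=O)o1)=C\C=C/C=C\C=C(C)/c1cc(OC)c(C)c(=O)o1
A7 | alternative 3 | cis-7,8-dimethyl-7,8-bis(4-methoxy-3-methyl-2-oxo-2H-pyran-6-yl)cycloocta-1,3,5-triene (meso) | C[C@]1(c2cc(OC)c(C)c(=O)o2)/C=C\C=C/C=C\[C@@]1(C)c3cc(OC)c(C)c(=O)o3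
A8 | alternative 3 | cis-fused 7,8-dimethyl-7,8-bis(4-methoxy-3-methyl-2-oxo-2H-pyran-6-yl)bicyclo[4.2.0]octa-2,4-diene (meso, six-membered ring syn to the methyls) | C1=C[C@@H]2[C@H](C=C1)[C@@](C)(c3cc(OC)c(C)c(=O)o3)[C@@]2(C)c1cc(OC)c(C)c(=O)o1
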